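c(product) in the amber run reads 23.7 mM at 19 min, but 41.7 mM and 43.5 mM at 110 min and 130 min.

| setting | amber | teal | red | violet | green |
|---|---|---|---|---|---|
| starting material | 200 mM | 80.0 mM | 300 mM | 200 mM | 200 mM |
| free catalyst | 10.0 mM | 10.0 mM | 10.0 mM | 15.0 mM | 10.0 mM |
| time |  |  |  |  | 320 min |

| run | time / min | [product] / mM |
|---|---|---|
| amber run | 19 | 23.7 |
| amber run | 37 | 33.3 |
| amber run | 56 | 37.2 |
| amber run | 74 | 37.7 |
| amber run | 93 | 41.0 |
| amber run | 110 | 41.7 |
| amber run | 130 | 43.5 |
| teal run | 19 | 11.5 |
| teal run | 37 | 16.9 |
| teal run | 56 | 20.7 |
| teal run | 74 | 24.5 |
| teal run | 93 | 25.5 |
| teal run | 110 | 24.8 |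
| teal run | 130 | 25.4 |
| red run | 19 | 28.2 |
| red run | 37 | 42.2 |
| red run | 56 | 46.3 |
| red run | 74 | 47.3 |
| red run | 93 | 47.9 |
| red run | 110 | 51.6 |
| red run | 130 | 52.1 |
| violet run | 19 | 25.4 |
| violet run | 37 | 38.0 |
| violet run | 56 | 44.0 |
| violet run | 74 | 45.2 |
| violet run | 93 | 47.6 |
| violet run | 110 | 50.1 |
| violet run | 130 | 49.5 |

(each reading ± 1 mM)

- apparent order in [starting material] of the starting rate, round the charge of the amber run (the rate where two percent of its starting material have turned into product) (one fixed amount of product, the same in the runs compared)
- apparent order in [free catalyst] of the starting rate, round the charge of the amber run (the rate where two percent of its starting material have turned into product)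
- product in the green run at 320 min, as a share of the starting material charged

- Overall: starting material -> product, with free catalyst as catalyst.
- Constant volume, constant temperature.
- What is held in complexes is read along with the free species.
- An order is taken over about fifteen percent of the charge, up and down.

So the early rate and the late level are two regimes, and the question is where one hands over to the other. The last two amber readings average 42.6 mM, the stop level. The first reading gives a mean early rate of 1.25 mM min⁻¹.

The stop level is not an equilibrium share. Read in the same way, it is 31.4% of the charge in the teal run and 17.3% in the red run. This points to kinetic rather than thermodynamic control.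

The crossing can therefore be put in one time. The stall time, the stop level divided by the early rate, 34.2 min for amber, is the time the early rate would need to make the stop level. The amber reading at 19 min stands before it, and the one at 130 min after it.

The green run has the amber charge, and 320 min is later than the crossing. The reckoning here therefore takes the amber stop level as the green result, 21.3% of the charge, a reading with the scatter of 1 mM per point.

The forecast gives orders of 0.65 and 0.8 and a green share of 24.5%, higher than this share, reading the late climb as “logarithmic creep”.

The green run gives 21.8% at 320 min, which is 9.36 stall times on, against the 21.3% reckoned here; the orders are 0.69 in c(starting material) and 0.57 in c(free catalyst).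

2 free catalyst ⇌ catalyst dimer, settled at all times (9730 M⁻¹); free catalyst + starting material → product + free catalyst (31.74 M⁻¹ min⁻¹); 2 starting material → homo dimer (1.110 M⁻¹ min⁻¹); 2 starting material ⇌ idle substrate dimer, settled at all times (9.640 M⁻¹) The stop comes from the conversion of starting material into homo dimer: the green run without that step gives 99.3%, against 21.8%. In the violet run the stall time reads 37.3 min, and c(product) comes to a quarter of the violet charge, 50.0 mM, at 177 min, which is 4.75 stall times on.

Readings and results were generated by integration from invented constants, and the scatter is random.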